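**Retrosynthetic overview**

1. The strategy rests on a hidden twofold symmetry. Ring A of the (2R,3S)-flavan-3-ol carries at C6 and at C8 the same arm in the same configuration: a Cx methine with a 4-hydroxyphenyl group, bonded to C3 of a 2R,3S,4S,5S tetrahydrofuran. Without C2, C3 and C4 of ring C the core is a 2,4-disubstituted phloroglucinol with a twofold axis through the hydroxyl-bearing carbon between the arms and the unsubstituted carbon, so the two hydroxyls beside that carbon (future O1 and 5-OH) are homotopic.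
2. Ring C is closed last. The free carbon is aminomethylated, and the derived ortho-quinone methide takes up (E)-4-benzyloxystyryl acetate in a (4+2) addition that forms C4–C3 and O1–C2. Acetate removal and hydrogenolysis finish.
3. The symmetric core comes from phloroglucinol (ring A, bought) and two equivalents of one arm carbinol, by acid-catalysed 1,6-addition to its para-quinone methide; this creates both Cx centres.
4. The arm is built as a γ-lactone: auxiliary-controlled syn-aldol and lactonisation (C4, C5), lactone enolate aldol (C3), then aryllithium addition to lactone and Weinreb amide and hemiketal reduction (C2, cis to C3).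
5. Order of ring formation: tetrahydrofuran rings of the arm (lactone, then cyclic ether), ring A unchanged from phloroglucinol, ring C last.

Key step: step 14

Arm numbering used below: O1, C2 (2,4-dioxygenated aryl; the lactone carbonyl in early intermediates), C3 (carries Cx), C4 (acyl group), C5 (4-oxygenated aryl).

Assumption: the carbinol carbon made in step 5 is carried as both epimers because it becomes planar in step 10; the enantiomer of the acid to be used for step 10 is the one that proves to steer phloroglucinol to the required face of Cx.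

**Route**

Step 1
Reactants: 1 (S)-4-benzyloxazolidin-2-one; 2 methyl 4-chloro-4-oxobutanoate
Product: 3 (S)-4-benzyl-3-(4-methoxy-4-oxobutanoyl)oxazolidin-2-one
Conditions: n-BuLi, THF, −78 °C; then 2, −78 to 0 °C
Reagents that add atoms: none
Why: N-acylation of the lithiated oxazolidinone by the acid chloride gives the imide, the methyl ester being untouched at low temperature.

Step 2
Reactants: 3; 4 4-(benzyloxy)benzaldehyde
Product: 6 trans-lactone imide (arm C4 S and C5 S), via syn-aldol adduct 5 (not isolated)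
Conditions: Bu2BOTf, iPr2NEt, CH2Cl2, 0 °C; 4, −78 to 0 °C; NaH2PO4/Na2HPO4 buffer (pH 7), MeOH, 30% H2O2, 0 °C; PPTS (cat.), CH2Cl2, rt
Reagents that add atoms: none
Why: Evans syn-aldol through the Z boron enolate and a chair transition state, in which the (S)-benzyl auxiliary sets both new centres, after which the benzylic hydroxyl closes onto the methyl ester and the syn adduct gives the 4,5-trans γ-lactone.

Step 3
Reactants: 6
Product: 7 (2S,3S)-2-[4-(benzyloxy)phenyl]-5-oxooxolane-3-carboxylic acid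
Conditions: LiOH, 30% H2O2, THF/H2O, 0 °C; aq. Na2SO3; HCl to pH 2
Reagents that add atoms: hydrogen peroxide (as LiOOH), OO
Why: Lithium hydroperoxide attacks the exocyclic imide carbonyl (standard auxiliary cleavage), the auxiliary is recovered, and the trans acid is also the thermodynamically preferred one.

Step 4
Reactants: 7
Product: 8 (2S,3S)-2-[4-(benzyloxy)phenyl]-N-methoxy-N-methyl-5-oxooxolane-3-carboxamide
Conditions: MeNHOMe·HCl, EDC·HCl, HOBt, iPr2NEt, CH2Cl2, 0 °C to rt
Reagents that add atoms: N,O-dimethylhydroxylamine hydrochloride, CNOC.Cl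
Why: Carbodiimide amide coupling installs the Weinreb amide, the acyl group that will stop an aryllithium at the ketone stage.

Step 5
Reactants: 8; 9 4-[(tert-butyldimethylsilyl)oxy]benzaldehyde
Product: 11 bis-silylated aldol lactone (C3 side chain trans to the C4 amide; silyloxy carbon as both epimers), via lithium aldolate 10 (not isolated)
Conditions: LiN(SiMe3)2, THF, −78 °C; 9, −78 °C; TBSOTf, −78 to −30 °C
Reagents that add atoms: tert-butyldimethylsilyl triflate, CC(C)(C)[Si](C)(C)OS(=O)(=O)C(F)(F)F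
Why: Kinetic deprotonation takes the lactone CH2 (more acidic and less hindered than the tertiary amide C–H), the enolate undergoes aldol addition anti to the C4 substituent so that C3 is set trans to C4, and silylation of the aldolate in the flask blocks retro-aldol.

Step 6
Reactants: 12 4-bromobenzene-1,3-diol
Product: 13 2,4-bis(benzyloxy)-1-bromobenzene
Conditions: BnBr, K2CO3, DMF, rt
Reagents that add atoms: benzyl bromide, BrCc1ccccc1
Why: Williamson etherification of both phenols.

Step 7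
Reactants: 11; 13
Product: 15 hemiketal diaryl ketone (C2 hemiketal as anomer mixture), via aryllithium 14 (not isolated)
Conditions: 13 (3 equiv), n-BuLi, THF, −78 °C; then 11, −78 to −40 °C; aq. NH4Cl
Reagents that add atoms: none
Why: Bromine–lithium exchange gives the aryllithium, which adds once to the Weinreb amide (chelated tetrahedral intermediate, ketone on work-up) and once to the lactone (lithium hemiketal), so that both 2,4-bis(benzyloxy)phenyl groups enter in one operation.

Step 8
Reactants: 15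
Product: 16 tetrahydrofuran bis-silyl ether (C2 R with the aryl cis to the C3 side chain)
Conditions: Et3SiH, BF3·OEt2, CH2Cl2, −78 °C; Et3N then aq. NaHCO3 at −78 °C
Reagents that add atoms: none
Why: Ionic hydrogenation of the hemiketal, in which BF3 gives the 2-aryl oxocarbenium ion and triethylsilane delivers hydride anti to the C3 side chain, sets C2 with the aryl cis to C3, while the deactivated 2,4-dialkoxyaryl ketone should not be reduced at −78 °C and the cold quench avoids acid epimerisation at C2.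

Step 9
Reactants: 16
Product: 17 arm carbinol with free para-hydroxyphenyl group (carbinol carbon as both epimers)
Conditions: Bu4NF, AcOH, THF, 0 °C to rt
Reagents that add atoms: none
Why: Fluoride cleaves the aryl and the benzylic silyl ether, and acetic acid buffers the medium so that the ketone and the para-hydroxybenzylic alcohol do not meet strong base.

Step 10
Reactants: 17; 18 phloroglucinol
Product: 19 2,4-bis-armed phloroglucinol (both Cx S)
Conditions: 17 (2.05 equiv), 3,3'-bis(2,4,6-triisopropylphenyl)-1,1'-binaphthalene-2,2'-diyl hydrogen phosphate [TRIP, 10 mol%; the antipode that gives S at both Cx], 4 Å MS, CH2Cl2/MeCN, 0 °C to rt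
Reagents that add atoms: none
Why: The phosphoric acid dehydrates the para-hydroxybenzylic alcohol to a para-quinone methide and delivers phloroglucinol in a 1,6-addition (vinylogous Friedel–Crafts alkylation) inside the hydrogen-bonded complex, so that both carbinol epimers converge, Cx is set under catalyst control, the second arm gives the same compound at either remaining carbon, and the weak acid should leave the 2-aryl tetrahydrofuran ethers intact (the all-benzyl carbinol would need an acid strong enough to open them, which is why the Cx aryl is carried with a free hydroxyl from here on).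

Step 11
Reactants: 19
Product: 20 2,4-bis-armed 6-(dimethylaminomethyl)phloroglucinol
Conditions: CH2=NMe2+ I− (1.05 equiv), CH2Cl2/MeCN, 0 °C to rt; aq. NaHCO3
Reagents that add atoms: dimethylmethyleneiminium iodide, C=[N+](C)C.[I-]
Why: Mannich aminomethylation at the only free carbon of the phloroglucinol ring, which is far more nucleophilic than the ortho positions of the para-hydroxyphenyl groups.

Step 12
Reactants: 21 1-(benzyloxy)-4-ethynylbenzene
Product: 23 potassium (E)-{2-[4-(benzyloxy)phenyl]vinyl}trifluoroborate, via catechol boronate 22 (not isolated)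
Conditions: catecholborane, THF, 70 °C; then aq. KHF2, rt
Reagents that add atoms: catecholborane, B1Oc2ccccc2O1; potassium hydrogen difluoride, [K+].[F-].F
Why: syn-Hydroboration of the terminal alkyne places boron at the terminus with E geometry, and KHF2 converts the boronate into the stable trifluoroborate.

Step 13
Reactants: 23
Product: 24 (E)-2-[4-(benzyloxy)phenyl]vinyl acetate
Conditions: AcOH, CuBr (10 mol%), DMAP (20 mol%), 4 Å MS, O2 (1 atm), MeCN, 40 °C
Reagents that add atoms: acetic acid, CC(=O)O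
Why: Copper-catalysed oxidative C–O coupling of an alkenyl trifluoroborate with a carboxylic acid (Chan–Lam type) proceeds with retention of alkene geometry.

Step 14
Reactants: 20; 24
Product: 27 3-O-acetyl cycloadduct (ring C closed; (2R,3S) 2,3-trans), via methiodide 25 (not isolated), via ortho-quinone methide 26 (not isolated)
Conditions: 24 (5 equiv), MeI (1.05 equiv), MeCN, 0 °C then 50 °C; aq. NaHCO3
Reagents that add atoms: none
Why: Proposed new method: methyl iodide quaternises the benzylic amine and the trimethylammonium salt 25 loses trimethylamine on warming to give the methylene ortho-quinone methide 26, which is one and the same species whichever of the two symmetry-related flanking hydroxyls becomes the carbonyl. Its O=C–C=CH2 unit then adds across the electron-rich alkene of 24 in an inverse-demand hetero-Diels–Alder reaction; the closest known reaction type is the (4+2) addition of Mannich-base-derived ortho-quinone methides to styrenes and β-alkylstyrenes to give 2-arylchromans, to which a β-acyloxy group on the styrene is new. Ring C is closed in this six-membered (4+2) mode, C4–C3 and O1–C2 being formed on one face of the alkene. The orientation is expected because the para-benzyloxyphenyl ring stabilises positive charge at its own carbon far better than acetoxy does at the other, so the acetoxy-bearing carbon attacks the methylene and the benzylic carbon ends on oxygen. The trans relation of C2 and C3 is carried over from the E alkene, whereas their absolute sense (2R,3S) requires one alkene face to react and is left to the Cx centre of the arm next to the reacting oxygen, whose aryl and tetrahydrofuranyl groups shield opposite faces of the diene. No choice between the two hydroxyls is needed, and benzyl ethers, ketones and cyclic ethers are spectators.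

Step 15
Reactants: 27
Product: 28 flavan-3-ol with benzylated arms and ring B
Conditions: K2CO3, MeOH/THF, 0 °C to rt, argon
Reagents that add atoms: none
Why: Base-catalysed transesterification removes the secondary acetate under conditions that benzyl ethers and the 3-aroyl tetrahydrofurans should tolerate.

Step 16
Reactants: 28
Product: 29 target compound
Conditions: H2 (1 atm), 10% Pd/C, THF/MeOH, rt
Reagents that add atoms: none
Why: Hydrogenolysis cleaves the eleven benzyl ethers, while the cyclic benzylic ethers and the hydrogen-bonded aryl ketones react much more slowly, so the reaction is stopped at the calculated hydrogen uptake.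

**Compound list**

1 | (S)-4-benzyloxazolidin-2-one | O=C1N[C@@H](Cc2ccccc2)CO1 | starting material
2 | methyl 4-chloro-4-oxobutanoate | COC(=O)CCC(Cl)=O | starting material
3 | (S)-4-benzyl-3-(4-methoxy-4-oxobutanoyl)oxazolidin-2-one | COC(=O)CCC(=O)N1[C@@H](Cc2ccccc2)COC1=O | intermediate
4 | 4-(benzyloxy)benzaldehyde | O=Cc1ccc(OCc2ccccc2)cc1 | starting material
5 | syn-aldol adduct, methyl (3S,4S)-3-[(S)-4-benzyl-2-oxooxazolidine-3-carbonyl]-4-[4-(benzyloxy)phenyl]-4-hydroxybutanoate (not isolated) | O=C(N1[C@@H](Cc2ccccc2)COC1=O)[C@@H](CC(=O)OC)[C@H](O)c1ccc(OCc2ccccc2)cc1 | intermediate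
6 | (S)-4-benzyl-3-{(2S,3S)-2-[4-(benzyloxy)phenyl]-5-oxooxolane-3-carbonyl}oxazolidin-2-one (aryl and acyl trans) | O=C(N3[C@@H](Cc4ccccc4)COC3=O)[C@H]1CC(=O)O[C@@H]1c1ccc(OCc2ccccc2)cc1 | intermediate
7 | (2S,3S)-2-[4-(benzyloxy)phenyl]-5-oxooxolane-3-carboxylic acid | O=C(O)[C@H]1CC(=O)O[C@@H]1c1ccc(OCc2ccccc2)cc1 | intermediate
8 | (2S,3S)-2-[4-(benzyloxy)phenyl]-N-methoxy-N-methyl-5-oxooxolane-3-carboxamide | CON(C)C(=O)[C@H]1CC(=O)O[C@@H]1c1ccc(OCc2ccccc2)cc1 | intermediate
9 | 4-[(tert-butyldimethylsilyl)oxy]benzaldehyde | O=Cc1ccc(O[Si](C)(C)C(C)(C)C)cc1 | starting material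
10 | lithium aldolate of 8 and 9, side chain trans to the amide, alkoxide carbon as both epimers (not isolated) | CON(C)C(=O)[C@H]1[C@H](C(O[Li])c2ccc(O[Si](C)(C)C(C)(C)C)cc2)C(=O)O[C@@H]1c1ccc(OCc2ccccc2)cc1 | intermediate
11 | (2S,3S,4R)-2-[4-(benzyloxy)phenyl]-4-{(tert-butyldimethylsilyloxy)[4-(tert-butyldimethylsilyloxy)phenyl]methyl}-N-methoxy-N-methyl-5-oxooxolane-3-carboxamide, silyloxy carbon as both epimers | CON(C)C(=O)[C@H]1[C@H](C(O[Si](C)(C)C(C)(C)C)c2ccc(O[Si](C)(C)C(C)(C)C)cc2)C(=O)O[C@@H]1c1ccc(OCc2ccccc2)cc1 | intermediate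
12 | 4-bromobenzene-1,3-diol | Oc1ccc(Br)c(O)c1 | starting material
13 | 2,4-bis(benzyloxy)-1-bromobenzene | Brc1ccc(OCc2ccccc2)cc1OCc1ccccc1 | intermediate
14 | 2,4-bis(benzyloxy)phenyllithium (not isolated) | [Li]c1ccc(OCc2ccccc2)cc1OCc1ccccc1 | intermediate
15 | hemiketal ketone: arm tetrahydrofuran with C2 bearing OH and 2,4-bis(benzyloxy)phenyl (anomer mixture), C3 bearing the bis-silylated side chain, C4 (S) 2,4-bis(benzyloxy)benzoyl, C5 (S) 4-benzyloxyphenyl; 3,4-trans, 4,5-trans | O=C(c2ccc(OCc3ccccc3)cc2OCc2ccccc2)[C@H]1[C@H](C(O[Si](C)(C)C(C)(C)C)c2ccc(O[Si](C)(C)C(C)(C)C)cc2)C(O)(c2ccc(OCc3ccccc3)cc2OCc2ccccc2)O[C@@H]1c1ccc(OCc2ccccc2)cc1 | intermediate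
16 | arm tetrahydrofuran bis-silyl ether: C2 (R) 2,4-bis(benzyloxy)phenyl cis to the C3 side chain, C4 (S) aroyl trans to C3 and C5, C5 (S) 4-benzyloxyphenyl; silyloxy carbon as both epimers | O=C(c2ccc(OCc3ccccc3)cc2OCc2ccccc2)[C@H]1[C@H](C(O[Si](C)(C)C(C)(C)C)c2ccc(O[Si](C)(C)C(C)(C)C)cc2)[C@H](c2ccc(OCc3ccccc3)cc2OCc2ccccc2)O[C@@H]1c1ccc(OCc2ccccc2)cc1 | intermediate
17 | arm carbinol: as 16 with C3 bearing CH(OH)(4-hydroxyphenyl), carbinol carbon as both epimers | O=C(c2ccc(OCc3ccccc3)cc2OCc2ccccc2)[C@H]1[C@H](C(O)c2ccc(O)cc2)[C@H](c2ccc(OCc3ccccc3)cc2OCc2ccccc2)O[C@@H]1c1ccc(OCc2ccccc2)cc1 | intermediate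
18 | phloroglucinol | Oc1cc(O)cc(O)c1 | starting material
19 | 2,4-bis-armed phloroglucinol: both arms (2R,3S,4S,5S)-tetrahydrofuran-3-yl with Cx (S) bearing 4-hydroxyphenyl; twofold symmetric | O=C(c7ccc(OCc9ccccc9)cc7OCc9ccccc9)[C@H]1[C@H]([C@@H](c7ccc(O)cc7)c2c(O)cc(O)c([C@H](c7ccc(O)cc7)[C@H]4[C@H](C(=O)c7ccc(OCc9ccccc9)cc7OCc9ccccc9)[C@@H](c7ccc(OCc9ccccc9)cc7)O[C@H]4c7ccc(OCc9ccccc9)cc7OCc9ccccc9)c2O)[C@H](c7ccc(OCc9ccccc9)cc7OCc9ccccc9)O[C@@H]1c7ccc(OCc9ccccc9)cc7 | intermediate
20 | 2,4-bis-armed 6-(dimethylaminomethyl)phloroglucinol (key-step precursor) | O=C(c7ccc(OCc9ccccc9)cc7OCc9ccccc9)[C@H]1[C@H]([C@@H](c7ccc(O)cc7)c2c(O)c(CN(C)C)c(O)c([C@H](c7ccc(O)cc7)[C@H]4[C@H](C(=O)c7ccc(OCc9ccccc9)cc7OCc9ccccc9)[C@@H](c7ccc(OCc9ccccc9)cc7)O[C@H]4c7ccc(OCc9ccccc9)cc7OCc9ccccc9)c2O)[C@H](c7ccc(OCc9ccccc9)cc7OCc9ccccc9)O[C@@H]1c7ccc(OCc9ccccc9)cc7 | intermediate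
21 | 1-(benzyloxy)-4-ethynylbenzene | C#Cc1ccc(OCc2ccccc2)cc1 | starting material
22 | (E)-2-{2-[4-(benzyloxy)phenyl]vinyl}-1,3,2-benzodioxaborole (not isolated) | B1(/C=C/c2ccc(OCc3ccccc3)cc2)Oc2ccccc2O1 | intermediate
23 | potassium (E)-{2-[4-(benzyloxy)phenyl]vinyl}trifluoroborate | [K+].F[B-](F)(F)/C=C/c1ccc(OCc2ccccc2)cc1 | intermediate
24 | (E)-2-[4-(benzyloxy)phenyl]vinyl acetate | CC(=O)O/C=C/c1ccc(OCc2ccccc2)cc1 | intermediate
25 | trimethylammonium iodide of 20 (not isolated) | O=C(c7ccc(OCc9ccccc9)cc7OCc9ccccc9)[C@H]1[C@H]([C@@H](c7ccc(O)cc7)c2c(O)c(C[N+](C)(C)C)c(O)c([C@H](c7ccc(O)cc7)[C@H]4[C@H](C(=O)c7ccc(OCc9ccccc9)cc7OCc9ccccc9)[C@@H](c7ccc(OCc9ccccc9)cc7)O[C@H]4c7ccc(OCc9ccccc9)cc7OCc9ccccc9)c2O)[C@H](c7ccc(OCc9ccccc9)cc7OCc9ccccc9)O[C@@H]1c7ccc(OCc9ccccc9)cc7.[I-] | intermediate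
26 | bis-armed 6-methylene ortho-quinone methide (not isolated) | O=C(c7ccc(OCc9ccccc9)cc7OCc9ccccc9)[C@H]1[C@H]([C@@H](c7ccc(O)cc7)C2=C(O)C(=C)C(=O)C([C@H](c7ccc(O)cc7)[C@H]4[C@H](C(=O)c7ccc(OCc9ccccc9)cc7OCc9ccccc9)[C@@H](c7ccc(OCc9ccccc9)cc7)O[C@H]4c7ccc(OCc9ccccc9)cc7OCc9ccccc9)=C2O)[C@H](c7ccc(OCc9ccccc9)cc7OCc9ccccc9)O[C@@H]1c7ccc(OCc9ccccc9)cc7 | intermediate
27 | (2R,3S)-3-O-acetyl flavan with arms at C6 and C8, benzyl ethers on the arm resorcinol and C5 aryl rings and on ring B (key-step product) | O=C(c7ccc(OCc9ccccc9)cc7OCc9ccccc9)[C@H]1[C@H]([C@@H](c7ccc(O)cc7)c2c(O)c3c(c([C@H](c7ccc(O)cc7)[C@H]4[C@H](C(=O)c7ccc(OCc9ccccc9)cc7OCc9ccccc9)[C@@H](c7ccc(OCc9ccccc9)cc7)O[C@H]4c7ccc(OCc9ccccc9)cc7OCc9ccccc9)c2O)O[C@H](c7ccc(OCc9ccccc9)cc7)[C@@H](OC(C)=O)C3)[C@H](c7ccc(OCc9ccccc9)cc7OCc9ccccc9)O[C@@H]1c7ccc(OCc9ccccc9)cc7 | intermediate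
28 | (2R,3S)-flavan-3-ol corresponding to 27 (free 3-OH) | O=C(c7ccc(OCc9ccccc9)cc7OCc9ccccc9)[C@H]1[C@H]([C@@H](c7ccc(O)cc7)c2c(O)c3c(c([C@H](c7ccc(O)cc7)[C@H]4[C@H](C(=O)c7ccc(OCc9ccccc9)cc7OCc9ccccc9)[C@@H](c7ccc(OCc9ccccc9)cc7)O[C@H]4c7ccc(OCc9ccccc9)cc7OCc9ccccc9)c2O)O[C@H](c7ccc(OCc9ccccc9)cc7)[C@@H](O)C3)[C@H](c7ccc(OCc9ccccc9)cc7OCc9ccccc9)O[C@@H]1c7ccc(OCc9ccccc9)cc7 | intermediate
29 | CNP0225367.3 | O=C(c1ccc(O)cc1O)[C@H]1[C@H]([C@@H](c2ccc(O)cc2)c2c(O)c3c(c([C@H](c4ccc(O)cc4)[C@H]4[C@H](C(=O)c5ccc(O)cc5O)[C@@H](c5ccc(O)cc5)O[C@H]4c4ccc(O)cc4O)c2O)O[C@H](c2ccc(O)cc2)[C@@H](O)C3)[C@H](c2ccc(O)cc2O)O[C@@H]1c1ccc(O)cc1 | target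

**Step count**

Total step count: 16. Longest linear sequence: 13 steps (1–5, 7–11, 14–16).

**Steps most likely to fail**

Step 14 (key step). The alkene may react through both of its faces, so that the (2S,3R) ring forms beside the wanted one. The quinone methide may also be lost to self-addition or to phenolic hydroxyls before the weakly nucleophilic enol acetate traps it. The fallback uses known chemistry and introduces ring C with its configuration already in place; it sets out from carbinol 17 and returns at target 29. (+)-Afzelechin F1, the (2R,3S)-flavan-3-ol itself and a commercial natural product, is alkylated at both free ring A carbons with two equivalents of 17 under the phosphoric acid conditions of step 10. C6 and C8 are both to be substituted, so no site question arises. This gives the bis-armed afzelechin F2, which carries the arm benzyl ethers and a free 4'-hydroxyl. Hydrogenolysis over 10% Pd/C as in step 16 then gives 29.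

Step 10. Phloroglucinol may be delivered to the wrong face of Cx. In the quinone methide conformer with C3–H eclipsing the exocyclic double bond, the C2 aryl, cis to the side chain, covers the face that must be attacked, and the catalyst has to overrule this. Incomplete second alkylation and tautomerisation of the quinone methide to a benzylidene tetrahydrofuran are further losses. The fallback alkylates before the C2 aryl exists; it sets out from 11 and returns at 19. Buffered Bu4NF/AcOH frees 11 to the para-hydroxybenzylic lactone F3. Here C2 is a planar lactone carbonyl and the hindered side of the quinone methide is the C4/C5 side, so substrate bias and catalyst should point the same way. Twofold alkylation of phloroglucinol under the step 10 conditions gives the bis(lactone-armed) phloroglucinol F4. Et3SiOTf/2,6-lutidine protects its five phenols as the pentakis(triethylsilyl) ether F5. Excess aryllithium 14 at −78 °C adds to both Weinreb amides and both lactones to give the bis-hemiketal bis-ketone F6. Et3SiH/BF3·OEt2 at −78 °C reduces both hemiketals to the bis-tetrahydrofuran silyl ether F7, and Bu4NF/AcOH returns 19.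

Step 7. The basic aryllithium may deprotonate instead of adding at the two hindered carbonyls, or the lithium hemiketal may open and take up a second aryl group. The fallback stages the two arylations, with a carboxylate protecting the C4 acyl carbon; it sets out from acid 7 and returns at 16. The dianion of 7 (LiN(SiMe3)2, 2.2 equiv) undergoes aldol addition to 9, and TBSOTf followed by mild aqueous work-up gives the bis-silylated lactone acid F8. After deprotonation of the acid, 14 adds only to the lactone at −78 °C to give the hemiketal acid F9. Et3SiH/BF3·OEt2 gives the 2,3-cis tetrahydrofuran acid F10. Coupling with MeNHOMe·HCl and EDC·HCl gives the tetrahydrofuran Weinreb amide F11, and a single addition of 14 gives 16.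

Further compounds

F1 | step 14 | (+)-afzelechin, (2R,3S)-2-(4-hydroxyphenyl)chromane-3,5,7-triol | Oc1cc(O)c2c(c1)O[C@H](c1ccc(O)cc1)[C@@H](O)C2
F2 | step 14 | 6,8-bis-armed (+)-afzelechin with benzylated arm resorcinol and C5 aryl rings and free 4'-OH | O=C(c7ccc(OCc9ccccc9)cc7OCc9ccccc9)[C@H]1[C@H]([C@@H](c7ccc(O)cc7)c2c(O)c3c(c([C@H](c7ccc(O)cc7)[C@H]4[C@H](C(=O)c7ccc(OCc9ccccc9)cc7OCc9ccccc9)[C@@H](c7ccc(OCc9ccccc9)cc7)O[C@H]4c7ccc(OCc9ccccc9)cc7OCc9ccccc9)c2O)O[C@H](c7ccc(O)cc7)[C@@H](O)C3)[C@H](c7ccc(OCc9ccccc9)cc7OCc9ccccc9)O[C@@H]1c7ccc(OCc9ccccc9)cc7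
F3 | step 10 | para-hydroxybenzylic lactone carbinol (desilylated 11, carbinol carbon as both epimers) | CON(C)C(=O)[C@H]1[C@H](C(O)c2ccc(O)cc2)C(=O)O[C@@H]1c1ccc(OCc2ccccc2)cc1
F4 | step 10 | 2,4-bis(lactone-armed) phloroglucinol with Weinreb amides at both C4 | CON(C)C(=O)[C@H]1[C@H]([C@@H](c7ccc(O)cc7)c2c(O)cc(O)c([C@H](c7ccc(O)cc7)[C@H]4[C@H](C(=O)N(C)OC)[C@@H](c7ccc(OCc9ccccc9)cc7)OC4=O)c2O)C(=O)O[C@@H]1c7ccc(OCc9ccccc9)cc7
F5 | step 10 | pentakis(triethylsilyl) ether of F4 | CON(C)C(=O)[C@H]1[C@H]([C@@H](c7ccc(O[Si](CC)(CC)CC)cc7)c2c(O[Si](CC)(CC)CC)cc(O[Si](CC)(CC)CC)c([C@H](c7ccc(O[Si](CC)(CC)CC)cc7)[C@H]4[C@H](C(=O)N(C)OC)[C@@H](c7ccc(OCc9ccccc9)cc7)OC4=O)c2O[Si](CC)(CC)CC)C(=O)O[C@@H]1c7ccc(OCc9ccccc9)cc7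
F6 | step 10 | bis-hemiketal bis-ketone pentakis(triethylsilyl) ether (hemiketal carbons as anomer mixtures) | O=C(c7ccc(OCc9ccccc9)cc7OCc9ccccc9)[C@H]1[C@H]([C@@H](c7ccc(O[Si](CC)(CC)CC)cc7)c2c(O[Si](CC)(CC)CC)cc(O[Si](CC)(CC)CC)c([C@H](c7ccc(O[Si](CC)(CC)CC)cc7)[C@H]4[C@H](C(=O)c7ccc(OCc9ccccc9)cc7OCc9ccccc9)[C@@H](c7ccc(OCc9ccccc9)cc7)OC4(O)c7ccc(OCc9ccccc9)cc7OCc9ccccc9)c2O[Si](CC)(CC)CC)C(O)(c7ccc(OCc9ccccc9)cc7OCc9ccccc9)O[C@@H]1c7ccc(OCc9ccccc9)cc7
F7 | step 10 | pentakis(triethylsilyl) ether of 19 | O=C(c7ccc(OCc9ccccc9)cc7OCc9ccccc9)[C@H]1[C@H]([C@@H](c7ccc(O[Si](CC)(CC)CC)cc7)c2c(O[Si](CC)(CC)CC)cc(O[Si](CC)(CC)CC)c([C@H](c7ccc(O[Si](CC)(CC)CC)cc7)[C@H]4[C@H](C(=O)c7ccc(OCc9ccccc9)cc7OCc9ccccc9)[C@@H](c7ccc(OCc9ccccc9)cc7)O[C@H]4c7ccc(OCc9ccccc9)cc7OCc9ccccc9)c2O[Si](CC)(CC)CC)[C@H](c7ccc(OCc9ccccc9)cc7OCc9ccccc9)O[C@@H]1c7ccc(OCc9ccccc9)cc7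
F8 | step 7 | bis-silylated aldol lactone acid (side chain trans to the carboxyl, silyloxy carbon as both epimers) | O=C(O)[C@H]1[C@H](C(O[Si](C)(C)C(C)(C)C)c2ccc(O[Si](C)(C)C(C)(C)C)cc2)C(=O)O[C@@H]1c1ccc(OCc2ccccc2)cc1
F9 | step 7 | hemiketal acid (C2 bearing OH and 2,4-bis(benzyloxy)phenyl, anomer mixture) | O=C(O)[C@H]1[C@H](C(O[Si](C)(C)C(C)(C)C)c2ccc(O[Si](C)(C)C(C)(C)C)cc2)C(O)(c2ccc(OCc3ccccc3)cc2OCc2ccccc2)O[C@@H]1c1ccc(OCc2ccccc2)cc1
F10 | step 7 | 2,3-cis tetrahydrofuran C4 carboxylic acid | O=C(O)[C@H]1[C@H](C(O[Si](C)(C)C(C)(C)C)c2ccc(O[Si](C)(C)C(C)(C)C)cc2)[C@H](c2ccc(OCc3ccccc3)cc2OCc2ccccc2)O[C@@H]1c1ccc(OCc2ccccc2)cc1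
F11 | step 7 | 2,3-cis tetrahydrofuran C4 Weinreb amide | CON(C)C(=O)[C@H]1[C@H](C(O[Si](C)(C)C(C)(C)C)c2ccc(O[Si](C)(C)C(C)(C)C)cc2)[C@H](c2ccc(OCc3ccccc3)cc2OCc2ccccc2)O[C@@H]1c1ccc(OCc2ccccc2)cc1
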